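The exchange on this starting complex is slow: in the beta run 62% of it still stood after 2.50 h. The same run still held 11% at 15.0 h, so I kept time in the reckoning, and I wanted a figure for each end of the ranking.

| setting | beta | epsilon | eta | birch | elm | maple | alder | cedar | ash |
|---|---|---|---|---|---|---|---|---|---|
| starting complex | 0.50 M | 0.50 M | 0.33 M | 0.50 M | 0.30 M | 0.80 M | 0.12 M | 0.50 M | 0.30 M |
| incoming ligand | 2.5 equiv | 2.5 equiv | 2.5 equiv | 2.50 equiv | 5.00 equiv | 2.50 equiv | 2.50 equiv | 2.50 equiv | 2.50 equiv |
| leaving ligand | 0.19 equiv | 1.3 equiv | 0.50 equiv | 0.500 equiv | 0.250 equiv | 1.00 equiv | 0.500 equiv | 1.00 equiv | 1.50 equiv |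
| protic impurity | 0.50 M | 0.50 M | 0.50 M | 0.500 M | 0.500 M | 0.500 M | 0.500 M | 1.50 M | 0.300 M |
| remark | run made earlier | run made earlier | run made earlier |  |  |  |  |  |  |
| time |  |  |  | 15 h | 15 h | 15 h | 15 h | 15 h | 15 h |

- beta (time / h: complex with one exchanged / %, starting complex / %): 2.50: 15, 62; 5.00: 24, 39; 8.00: 28, 24; 10.0: 31, 20; 12.0: 31, 16; 15.0: 32, 11
- epsilon (time / h: complex with one exchanged / %, starting complex / %): 1.00: 8, 82; 3.00: 21, 55; 5.00: 25, 41; 8.00: 34, 25; 12.0: 39, 15; 15.0: 42, 8
- eta (time / h: complex with one exchanged / %, starting complex / %): 1.33: 6, 81; 4.00: 15, 53; 8.00: 22, 29; 10.0: 27, 24; 15.0: 28, 11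

(standard deviation of a reading: 1.5 percentage points)

- the earlier runs were read with a standard deviation of 1.5 percentage points
- no earlier run changes the charge of protic impurity; that part of a forecast is a guess

- the flasks put in order of amount of complex with one exchanged, in percent of the starting complex charged, best first, at 15 h (birch / elm / maple / alder / cedar / ash)
- the amount of complex with one exchanged, in percent of the starting complex charged of the flask you put first, at 15 h
- the amount of complex with one exchanged, in percent of the starting complex charged of the flask you put last, at 15 h

The readings looked contradictory at first. The epsilon run at 15.0 h showed 8% of starting complex left and 42% of complex with one exchanged, so 50.0% of the charge had gone somewhere else. I took the second route to be reaction with protic impurity, first order in it, which is a guess because no earlier run changes that charge. If each route goes with its partner, the complex with one exchanged divided by the starting complex lost otherwise should rise in step with the molar ratio of incoming ligand to impurity. Dividing the one by the other gave 0.284 for eta at 4.00 h and 0.294 for epsilon at 5.00 h, so I carried their mean as the selectivity factor s, 0.289. I set beta aside because it ended at 32%, lower than epsilon's 42% on the same charges but for leaving ligand, which points to a further loss that s ignores.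

With incoming ligand X and impurity H held at their charges (pseudo-first-order), I let the starting complex decay with a constant k proportional to H + sX, and integrating gave complex with one exchanged = sX/(H + sX) · (1 − exp(−kt)). Eta supplied the scale: 0.159 h⁻¹ at H + sX = 0.739 M. Alder has a lower ratio of incoming ligand to impurity than any other flask, and there H + sX = 0.587 M gave k = 0.126 h⁻¹ and 12.6%. Maple has the highest ratio, and the same reckoning gave it 1.08 M, then 0.232 h⁻¹ and 52.0%, a rougher figure because its 0.80 M of starting complex is more than its 0.500 M of impurity.

The forecast put maple > elm > birch > ash > cedar > alder, with 55% first and 11% last, on the ground that “Early yield is only 33–45% of what is consumed, so a parallel path competes”. The flasks gave maple > birch > ash > elm > cedar > alder, with 51.4% first and 13.3% last.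

    starting complex + incoming ligand ⇌ leaving ligand + complex with one exchanged (K = 11.0, k = 2.40 × 10⁻⁵ M⁻¹ s⁻¹)
    complex with one exchanged + incoming ligand ⇌ leaving ligand + complex with two exchanged (K = 0.170, k = 5.10 × 10⁻⁵ M⁻¹ s⁻¹)
    starting complex → decomposition product (k = 1.00 × 10⁻⁷ s⁻¹)
    protic impurity + starting complex → quenched substrate (k = 5.30 × 10⁻⁵ M⁻¹ s⁻¹)

Alder gave 13.3% against my 12.6%, and maple gave 51.4% against my 52.0%. I put the same s on a neighbour of alder with impurity cut to 0.20 M. H + sX fell to 0.287 M, so k became 0.0616 h⁻¹ and the share rose to 30.2%. That gave 39.7% of starting complex left and 18.2% of complex with one exchanged. The neighbour held 42% of starting complex and 18.6% of complex with one exchanged.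

The runs are simulated for substances that don't exist.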